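Every carbon of the cyclohexane ring bears oxygen, and the two acetoxy carbons (C1, beside the diol; C6, beside the quaternary epoxide carbon C5) are vicinal. Reading C5 as a former ketone turns the C1–C6 bond into an aldol bond and the ring into a hexopyranose turned inside out. The key step is a mercury-catalysed Ferrier carbocyclisation of a D-galactose-derived (Z)-6-O-acetyl-hex-5-enopyranoside: in one operation the oxane ring opens, C6 adds to C1 to close the carbocycle, both new stereocentres are set, the C6 acetate is delivered and a C5 ketone remains for the branch carbon and the epoxide. The precursor is a methyl glycoside, not a carbocycle.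

Key step: step 6

Remark on locants: sugar numbering is kept throughout; C1–C6 of the galactoside become ring carbons C1–C6 of the carbocycle and C7 is the carbon added at C5; α is the ring face that carries the C2 oxygen, β the face that carries the C3 oxygen (Bn = benzyl, PMB = 4-methoxybenzyl).
Assumption: in the carbocyclisation the new C1 hydroxyl forms trans to the C3 ether (axial, α) and the (Z)-enol acetate gives the equatorial C6 acetate (α), as is usual for this reaction class; the endgame is built on this outcome.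

Step 1
Reactants: 1 methyl α-D-galactopyranoside
Product: 2 methyl 4,6-O-(4-methoxybenzylidene)-α-D-galactopyranoside
Conditions: 4-MeOC6H4CH(OMe)2, CSA (cat.), DMF, 60 °C, reduced pressure
Reagents that add atoms: 4-methoxybenzaldehyde dimethyl acetal COc1ccc(C(OC)OC)cc1
Why: Acid-catalysed transacetalisation under removal of methanol gives the thermodynamic six-membered 4,6-O-arylidene acetal across the primary O6 and the axial O4, and the new acetal centre equilibrates to the isomer with the aryl group equatorial on the 1,3-dioxane chair.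

Step 2
Reactants: 2 methyl 4,6-O-(4-methoxybenzylidene)-α-D-galactopyranoside
Product: 3 methyl 2,3-di-O-benzyl-4,6-O-(4-methoxybenzylidene)-α-D-galactopyranoside
Conditions: NaH, BnBr, Bu4NI (cat.), DMF, 0 °C to rt
Reagents that add atoms: benzyl bromide BrCc1ccccc1
Why: Williamson etherification of the two remaining secondary alkoxides with benzyl bromide; no stereocentre is touched and the acetal is stable to base.

Step 3
Reactants: 3 methyl 2,3-di-O-benzyl-4,6-O-(4-methoxybenzylidene)-α-D-galactopyranoside
Product: 4 methyl 2,3-di-O-benzyl-4-O-(4-methoxybenzyl)-α-D-galactopyranoside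
Conditions: BH3·THF, Cu(OTf)2 (5 mol%), CH2Cl2, 0 °C to rt
Reagents that add atoms: none
Why: Regioselective reductive opening of the arylidene acetal: the Lewis acid–borane pair binds the more accessible O6, the acetal C–O6 bond ionises and hydride quenches the 4-methoxybenzyl oxocarbenium ion, which leaves the PMB ether on O4 and frees the primary hydroxyl with no change at any ring stereocentre.

Step 4
Reactants: 4 methyl 2,3-di-O-benzyl-4-O-(4-methoxybenzyl)-α-D-galactopyranoside
Product: 5 methyl 2,3-di-O-benzyl-4-O-(4-methoxybenzyl)-α-D-galacto-hexodialdo-1,5-pyranoside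
Conditions: Dess–Martin periodinane, CH2Cl2, 0 °C to rt
Reagents that add atoms: none
Why: Dess–Martin oxidation of the primary alcohol stops at the aldehyde under neutral, amine-free conditions that avoid β-elimination of the C4 ether and leave the benzyl and PMB ethers alone.

Step 5
Reactants: 5 methyl 2,3-di-O-benzyl-4-O-(4-methoxybenzyl)-α-D-galacto-hexodialdo-1,5-pyranoside
Product: 6 methyl (Z)-6-O-acetyl-2,3-di-O-benzyl-4-O-(4-methoxybenzyl)-β-L-arabino-hex-5-enopyranoside
Conditions: Ac2O, K2CO3, MeCN, 80 °C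
Reagents that add atoms: acetic anhydride CC(=O)OC(C)=O
Why: Enol ester formation by carbonate-mediated enolisation of the aldehyde toward C5 and O-acetylation of the enolate, which is expected to give the Z isomer because the enolate oxygen sits cis to the ring oxygen and away from the C4 substituent; the C5 stereocentre is deliberately erased here.

Step 6
Reactants: 6 methyl (Z)-6-O-acetyl-2,3-di-O-benzyl-4-O-(4-methoxybenzyl)-β-L-arabino-hex-5-enopyranoside
Product: 8 6α-acetoxy-2α,3β-bis(benzyloxy)-1α-hydroxy-4β-(4-methoxybenzyloxy)cyclohexan-5-one, via open-chain mercurio keto-aldehyde 7 (not isolated)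
Conditions: Hg(OCOCF3)2 (10 mol%), acetone/H2O 4:1, 0 °C to rt
Reagents that add atoms: water O
Why: Hydroxymercuration of the enol acetate puts mercury on C6 and water on C5, the resulting hemiketal collapses to the C5 ketone while C1 loses methanol to become an aldehyde (open-chain 7), and the mercury enolate then adds to that aldehyde and releases divalent mercury for the next turnover. The closest known reaction type is the Ferrier carbocyclisation of hex-5-enopyranosides in its 6-O-acyl version, which gives fully oxygenated cyclohexanones. The single ring is closed in a 6-(enolexo)-exo-trig aldol mode through a chair transition state in which the C2 and C3 ethers stay equatorial. The C1 carbinol centre is controlled by the C3 benzyloxy group (new hydroxyl trans to it, hence axial and α), and C6 is controlled by the Z geometry of the enol acetate, which is carried into the enolate and places the acetoxy group equatorial (α). The step needs this C1/C6 diastereoselectivity and attack of the metal on the electron-rich enol ester rather than ester hydrolysis; the C3 substituent, the defined enol geometry and the near-neutral aqueous acetone secure them, and the mild conditions keep the β-hydroxy ketone from eliminating.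

Step 7
Reactants: 8 6α-acetoxy-2α,3β-bis(benzyloxy)-1α-hydroxy-4β-(4-methoxybenzyloxy)cyclohexan-5-one
Product: 9 6α-acetoxy-2α,3β-bis(benzyloxy)-4β-(4-methoxybenzyloxy)-5-methylenecyclohexan-1α-ol
Conditions: Zn, CH2Br2, TiCl4, THF/CH2Cl2, 0 °C to rt
Reagents that add atoms: dibromomethane BrCBr
Why: Takai–Lombardo methylenation with the non-basic zinc–titanium gem-dimetallic reagent converts the hindered ketone into the exocyclic alkene without enolising the α-acetoxy-β-hydroxy ketone and without touching the acetate; no stereocentre is formed.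

Step 8
Reactants: 9 6α-acetoxy-2α,3β-bis(benzyloxy)-4β-(4-methoxybenzyloxy)-5-methylenecyclohexan-1α-ol
Product: 10 6α-acetoxy-2α,3β-bis(benzyloxy)-5α,7-epoxy-4β-(4-methoxybenzyloxy)-5β-methylcyclohexan-1α-ol (spiro-epoxide)
Conditions: VO(acac)2 (5 mol%), t-BuOOH, CH2Cl2, 0 °C to rt
Reagents that add atoms: tert-butyl hydroperoxide CC(C)(C)OO
Why: Hydroxyl-directed vanadium-catalysed epoxidation in which the axial C1 hydroxyl, syn-axial to the α face of the exocyclic alkene, binds the vanadium alkylperoxide and delivers oxygen to that face while the axial C4 PMB ether shields the β face, so the C5 oxygen is set α and C7 β.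

Step 9
Reactants: 10 6α-acetoxy-2α,3β-bis(benzyloxy)-5α,7-epoxy-4β-(4-methoxybenzyloxy)-5β-methylcyclohexan-1α-ol (spiro-epoxide)
Product: 11 6α-acetoxy-5β-(benzoyloxymethyl)-2α,3β-bis(benzyloxy)-4β-(4-methoxybenzyloxy)cyclohexane-1α,5α-diol
Conditions: PhCO2H (3 equiv), PhCO2Cs (0.3 equiv), DMF, 70 °C
Reagents that add atoms: benzoic acid OC(=O)c1ccccc1
Why: Carboxylate opening of the 2,2-disubstituted terminal epoxide by SN2 attack at the unhindered CH2 carbon installs the primary benzoate and leaves the C5–O bond intact, so the tertiary carbinol keeps its α configuration; the excess of benzoic acid buffers the medium against acetyl migration.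

Step 10
Reactants: 11 6α-acetoxy-5β-(benzoyloxymethyl)-2α,3β-bis(benzyloxy)-4β-(4-methoxybenzyloxy)cyclohexane-1α,5α-diol
Product: 12 6α-acetoxy-5β-(benzoyloxymethyl)-2α,3β-bis(benzyloxy)cyclohexane-1α,4β,5α-triol
Conditions: DDQ, CH2Cl2/pH 7 buffer 10:1, 0 °C to rt
Reagents that add atoms: none
Why: Oxidative cleavage of the electron-rich PMB ether by DDQ (benzylic hydride abstraction and hydrolysis of the oxocarbenium ion) frees the axial C4 hydroxyl while benzyl ethers, esters and the free hydroxyls are untouched.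

Step 11
Reactants: 12 6α-acetoxy-5β-(benzoyloxymethyl)-2α,3β-bis(benzyloxy)cyclohexane-1α,4β,5α-triol
Product: 15 1β,6α-diacetoxy-5β-(benzoyloxymethyl)-2α,3β-bis(benzyloxy)-4α,5α-epoxycyclohexane, via bis-triflate 13 (not isolated), via epoxy triflate 14 (not isolated)
Conditions: Tf2O (2.2 equiv), pyridine, CH2Cl2, −30 to 0 °C; then Bu4NOAc (4 equiv), MeCN, 0 °C to rt
Reagents that add atoms: tetrabutylammonium acetate CCCC[N+](CCCC)(CCCC)CCCC.CC(=O)[O-]
Why: Both secondary axial hydroxyls are triflated whereas the tertiary one is not; the C5 oxygen, anti-periplanar to the axial C4 triflate, then closes the α-epoxide by intramolecular SN2 (Williamson-type closure with inversion at C4), and acetate displaces the axial C1 triflate by intermolecular SN2 with inversion to give the β-acetate, the cis-disposed C2 and C6 substituents being unable to participate.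

Step 12
Reactants: 15 1β,6α-diacetoxy-5β-(benzoyloxymethyl)-2α,3β-bis(benzyloxy)-4α,5α-epoxycyclohexane
Product: 16 1β,6α-diacetoxy-5β-(benzoyloxymethyl)-4α,5α-epoxycyclohexane-2α,3β-diol (CNP0171674.1)
Conditions: H2 (1 atm), Pd(OH)2/C, EtOAc, rt
Reagents that add atoms: none
Why: Catalytic hydrogenolysis removes the two benzyl ethers under neutral conditions in which the non-benzylic trisubstituted epoxide, the acetates and the benzoate are inert, and no stereocentre is affected.

Compound list
1 | methyl α-D-galactopyranoside | CO[C@@H]1[C@H](O)[C@@H](O)[C@@H](O)[C@@H](CO)O1 | starting material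
2 | methyl 4,6-O-(4-methoxybenzylidene)-α-D-galactopyranoside (aryl equatorial on the dioxane chair) | CO[C@@H]1[C@H](O)[C@@H](O)[C@H]2O[C@@H](c3ccc(OC)cc3)OC[C@H]2O1 | intermediate
3 | methyl 2,3-di-O-benzyl-4,6-O-(4-methoxybenzylidene)-α-D-galactopyranoside | CO[C@@H]1[C@H](OCc3ccccc3)[C@@H](OCc3ccccc3)[C@H]2O[C@@H](c3ccc(OC)cc3)OC[C@H]2O1 | intermediate
4 | methyl 2,3-di-O-benzyl-4-O-(4-methoxybenzyl)-α-D-galactopyranoside (free 6-OH) | CO[C@@H]1[C@H](OCc2ccccc2)[C@@H](OCc2ccccc2)[C@@H](OCc2ccc(OC)cc2)[C@@H](CO)O1 | intermediate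
5 | methyl 2,3-di-O-benzyl-4-O-(4-methoxybenzyl)-α-D-galacto-hexodialdo-1,5-pyranoside (C6 aldehyde) | CO[C@@H]1[C@H](OCc2ccccc2)[C@@H](OCc2ccccc2)[C@@H](OCc2ccc(OC)cc2)[C@@H](C=O)O1 | intermediate
6 | methyl (Z)-6-O-acetyl-2,3-di-O-benzyl-4-O-(4-methoxybenzyl)-β-L-arabino-hex-5-enopyranoside (C5=C6 enol acetate of 5, acetoxy cis to the ring oxygen, C1–C4 unchanged) | CO[C@@H]1[C@H](OCc2ccccc2)[C@@H](OCc2ccccc2)[C@@H](OCc2ccc(OC)cc2)/C(=C/OC(C)=O)O1 | intermediate
7 | open-chain 6-O-acetyl-2,3-di-O-benzyl-4-O-(4-methoxybenzyl)-6-(trifluoroacetoxymercurio)hexos-5-ulose (C1 aldehyde, C5 ketone, C2–C4 as in 5; labile C6 centre drawn nominally; not isolated) | O=C[C@H](OCc1ccccc1)[C@@H](OCc1ccccc1)[C@@H](OCc1ccc(OC)cc1)C(=O)[C@H](OC(C)=O)[Hg]OC(=O)C(F)(F)F | intermediate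
8 | 6α-acetoxy-2α,3β-bis(benzyloxy)-1α-hydroxy-4β-(4-methoxybenzyloxy)cyclohexan-5-one (1-OH and 4-OPMB axial) | O[C@@H]1[C@H](OCc2ccccc2)[C@@H](OCc2ccccc2)[C@@H](OCc2ccc(OC)cc2)C(=O)[C@@H]1OC(C)=O | intermediate
9 | 6α-acetoxy-2α,3β-bis(benzyloxy)-4β-(4-methoxybenzyloxy)-5-methylenecyclohexan-1α-ol | O[C@@H]1[C@H](OCc2ccccc2)[C@@H](OCc2ccccc2)[C@@H](OCc2ccc(OC)cc2)C(=C)[C@@H]1OC(C)=O | intermediate
10 | spiro-epoxide of 9 across C5=C7, epoxide oxygen on the α face of C5, C7 β | O[C@@H]1[C@H](OCc2ccccc2)[C@@H](OCc2ccccc2)[C@@H](OCc2ccc(OC)cc2)[C@@]2(CO2)[C@@H]1OC(C)=O | intermediate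
11 | 6α-acetoxy-5β-(benzoyloxymethyl)-2α,3β-bis(benzyloxy)-4β-(4-methoxybenzyloxy)cyclohexane-1α,5α-diol | O[C@@H]1[C@H](OCc2ccccc2)[C@@H](OCc2ccccc2)[C@@H](OCc2ccc(OC)cc2)[C@@](O)(COC(=O)c2ccccc2)[C@@H]1OC(C)=O | intermediate
12 | 6α-acetoxy-5β-(benzoyloxymethyl)-2α,3β-bis(benzyloxy)cyclohexane-1α,4β,5α-triol | O[C@@H]1[C@H](OCc2ccccc2)[C@@H](OCc2ccccc2)[C@@H](O)[C@@](O)(COC(=O)c2ccccc2)[C@@H]1OC(C)=O | intermediate
13 | 1α,4β-bis(trifluoromethanesulfonate) of 12 (not isolated) | FC(F)(F)S(=O)(=O)O[C@@H]1[C@H](OCc2ccccc2)[C@@H](OCc2ccccc2)[C@@H](OS(=O)(=O)C(F)(F)F)[C@@](O)(COC(=O)c2ccccc2)[C@@H]1OC(C)=O | intermediate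
14 | 6α-acetoxy-5β-(benzoyloxymethyl)-2α,3β-bis(benzyloxy)-4α,5α-epoxycyclohexan-1α-yl trifluoromethanesulfonate (not isolated) | FC(F)(F)S(=O)(=O)O[C@@H]1[C@H](OCc2ccccc2)[C@@H](OCc2ccccc2)[C@@H]2O[C@]2(COC(=O)c2ccccc2)[C@@H]1OC(C)=O | intermediate
15 | 1β,6α-diacetoxy-5β-(benzoyloxymethyl)-2α,3β-bis(benzyloxy)-4α,5α-epoxycyclohexane | CC(=O)O[C@H]1[C@H](OCc2ccccc2)[C@@H](OCc2ccccc2)[C@@H]2O[C@]2(COC(=O)c2ccccc2)[C@@H]1OC(C)=O | intermediate
16 | 1β,6α-diacetoxy-5β-(benzoyloxymethyl)-4α,5α-epoxycyclohexane-2α,3β-diol, (1S,2R,3R,4S,5S,6R) with the locants used here (CNP0171674.1) | CC(=O)O[C@H]1[C@H](O)[C@@H](O)[C@@H]2O[C@]2(COC(=O)c2ccccc2)[C@@H]1OC(C)=O | target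

Total step count: 12. Longest linear sequence: 12 steps from methyl α-D-galactopyranoside (the route is fully linear).

Steps most likely to fail (the key step is ranked below these because it runs on the substrate class for which its reaction type is established; its stereochemical course is the assumption stated before the steps):

Step 11, the one-flask double displacement. The axial C1 triflate may undergo E2 elimination toward C2 or C6, or be attacked by pyridine, before acetate arrives, and acetate may attack C4 before the epoxide has closed. Fallback: the two events are separated, setting out from 11 while O4 is still protected. Triflation of its only secondary hydroxyl (Tf2O, pyridine, CH2Cl2, −30 °C) gives the 1α-triflate F1, and Bu4NOAc in MeCN inverts it to the 1β-acetate F2. DDQ then frees O4 to give the 4β,5α-diol F3, MsCl/Et3N gives the 4β-mesylate F4, and DBU in toluene closes the α-epoxide, returning to the route at 15.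

Step 9, the benzoate opening of the spiro-epoxide. Attack at the CH2 group next to the quaternary centre may be slow, and at the temperature needed the carboxylate may shuttle the C6 acetyl group to the cis C1 hydroxyl or to the tertiary alkoxide. Fallback: the spiro-epoxide is bypassed, setting out from 9. Hydrogen-bond-directed dihydroxylation (OsO4, TMEDA, CH2Cl2, −78 °C), guided to the α face by the axial C1 hydroxyl and anti to the axial C4 ether, gives the 1α,5α,7-triol F5. Selective benzoylation of its primary hydroxyl (BzCl, 2,4,6-collidine, CH2Cl2, −40 °C) returns to the route at 11.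

Step 7, the methylenation. The Lewis-acidic titanium reagent may dehydrate the β-hydroxy ketone or trigger its retro-aldol cleavage, or fail to engage a ketone flanked by two oxygenated carbons. Fallback: a two-stage Peterson olefination setting out from 8. Me3SiCH2MgCl with CeCl3 (THF, −78 °C) adds to the ketone faster than to the acetate to give the β-hydroxysilane F6, and acid-promoted elimination (aqueous HF, MeCN, 0 °C) returns to the route at 9.

Further compounds
F1 | step 11 | 6α-acetoxy-5β-(benzoyloxymethyl)-2α,3β-bis(benzyloxy)-5α-hydroxy-4β-(4-methoxybenzyloxy)cyclohexan-1α-yl trifluoromethanesulfonate | FC(F)(F)S(=O)(=O)O[C@@H]1[C@H](OCc2ccccc2)[C@@H](OCc2ccccc2)[C@@H](OCc2ccc(OC)cc2)[C@@](O)(COC(=O)c2ccccc2)[C@@H]1OC(C)=O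
F2 | step 11 | 1β,6α-diacetoxy-5β-(benzoyloxymethyl)-2α,3β-bis(benzyloxy)-4β-(4-methoxybenzyloxy)cyclohexan-5α-ol | CC(=O)O[C@H]1[C@H](OCc2ccccc2)[C@@H](OCc2ccccc2)[C@@H](OCc2ccc(OC)cc2)[C@@](O)(COC(=O)c2ccccc2)[C@@H]1OC(C)=O
F3 | step 11 | 1β,6α-diacetoxy-5β-(benzoyloxymethyl)-2α,3β-bis(benzyloxy)cyclohexane-4β,5α-diol | CC(=O)O[C@H]1[C@H](OCc2ccccc2)[C@@H](OCc2ccccc2)[C@@H](O)[C@@](O)(COC(=O)c2ccccc2)[C@@H]1OC(C)=O
F4 | step 11 | 4β-methanesulfonate of F3 | CC(=O)O[C@H]1[C@H](OCc2ccccc2)[C@@H](OCc2ccccc2)[C@@H](OS(C)(=O)=O)[C@@](O)(COC(=O)c2ccccc2)[C@@H]1OC(C)=O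
F5 | step 9 | 6α-acetoxy-2α,3β-bis(benzyloxy)-5β-(hydroxymethyl)-4β-(4-methoxybenzyloxy)cyclohexane-1α,5α-diol | O[C@@H]1[C@H](OCc2ccccc2)[C@@H](OCc2ccccc2)[C@@H](OCc2ccc(OC)cc2)[C@@](O)(CO)[C@@H]1OC(C)=O
F6 | step 7 | 6α-acetoxy-2α,3β-bis(benzyloxy)-4β-(4-methoxybenzyloxy)-5β-(trimethylsilylmethyl)cyclohexane-1α,5α-diol | O[C@@H]1[C@H](OCc2ccccc2)[C@@H](OCc2ccccc2)[C@@H](OCc2ccc(OC)cc2)[C@@](O)(C[Si](C)(C)C)[C@@H]1OC(C)=O
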